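**Plan**

1. Target numbering: quinone C1(=O), C2(OMe), C3(Me), C4(=O), C5(H), C6(side chain). The ring bond C5=C6 and the exocyclic C=CH2 on C6 together form a buta-1,3-diene-2,3-diyl unit, and O=C4–C3(Me)=C2(OMe)–C1=O is a ring-opened cyclobutenedione. The quinone is therefore the 6π-electrocyclisation product of a dienylketene.
2. Cuts, in order: ring bond C4–C5 (electrocyclisation of the ketene from a 4-dienyl-4-hydroxycyclobutenone); ring bond C1–C6 and the ester C–O bond (dienyllithium addition to 3-methoxy-4-methylcyclobutenedione, alkoxide trapped with angelic anhydride); the bond from the carbinol carbon to the diene (acylation of 2-lithio-3-stannylbutadiene).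
3. Forward: 2,3-bis(trimethylstannyl)butadiene acts as a diene 2,3-dianion. The first tin–lithium exchange joins the prenyl-bearing acyl unit, the second joins the squarate-derived dione, and the only ring closes in the last step.
4. Stereochemistry: the single (S) centre comes from catalyst-controlled (CBS) reduction of dienone 9. The (Z)-ester geometry comes from angelic anhydride. The tertiary carbinol centre of the cyclobutenone forms unselectively and is erased in the ring closure.

Key step: step 7

Remark: angelic anhydride 16 is taken as a purchasable reagent, and the ring carbinol carbon created in step 6 is carried as both epimers because step 7 turns it into a carbonyl carbon.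

**Step 1**
Reactants: 1 1,4-dichlorobut-2-yne
Product: 3 2,3-bis(trimethylstannyl)buta-1,3-diene, via chloroallenylstannane 2 (not isolated)
Conditions: Me3SnSnMe3 (2.1 equiv), MeLi, THF, −20 °C; then 1, −78 °C → rt
Reagents that add atoms: hexamethylditin, C[Sn](C)(C)[Sn](C)(C)C (used as trimethylstannyllithium, [Li][Sn](C)(C)C)
Why: Two successive SN2′ displacements by the stannyl anion, first on the propargylic chloride to give allene 2 and then at the central allene carbon of its allylic chloride, should give the 2,3-distannyl diene; this double substitution is the known way to this reagent.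

**Step 2**
Reactants: 4 4-methylpent-3-enoic acid
Product: 6 N-methoxy-N,4-dimethylpent-3-enamide, via acylimidazole 5 (not isolated)
Conditions: 1,1'-carbonyldiimidazole, CH2Cl2, 0 °C → rt; then MeNH(OMe)·HCl, rt
Reagents that add atoms: N,O-dimethylhydroxylamine hydrochloride, CNOC.Cl
Why: Weinreb amide synthesis through the acyl imidazole runs under near-neutral conditions, which should leave the β,γ-double bond out of conjugation.

**Step 3**
Reactants: 3 2,3-bis(trimethylstannyl)buta-1,3-diene; 6 N-methoxy-N,4-dimethylpent-3-enamide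
Product: 9 7-methyl-3-methylidene-2-(trimethylstannyl)octa-1,6-dien-4-one, via lithiodiene 7 (not isolated), via tetrahedral lithium adduct 8 (not isolated)
Conditions: MeLi (1.0 equiv), THF, −78 °C; then 6, −78 °C; aq. NH4Cl, −78 °C; crude ketone kept cold and used at once
Reagents that add atoms: none
Why: One tin–lithium exchange gives the 2-lithiodiene, and its addition to the amide stops at the chelated adduct 8 (Weinreb ketone synthesis), so the sensitive 2-acyldiene is released only on cold quench; no stereocentre is formed.

**Step 4**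
Reactants: 9 7-methyl-3-methylidene-2-(trimethylstannyl)octa-1,6-dien-4-one
Product: 11 (4S)-7-methyl-3-methylidene-2-(trimethylstannyl)octa-1,6-dien-4-ol, via catechol borate 10 (not isolated)
Conditions: (R)-1-methyl-3,3-diphenyltetrahydro-1H,3H-pyrrolo[1,2-c][1,3,2]oxazaborole (0.2 equiv), catecholborane, toluene, −78 °C; then MeOH, pH 7 buffer
Reagents that add atoms: none
Why: In this Corey–Bakshi–Shibata reduction the ketone should bind to the catalyst boron anti to the branched dienyl group (large) rather than the CH2-prenyl group (small), so the (R)-catalyst should deliver hydride to the face that gives the (4S)-alcohol, and catecholborane at −78 °C should give 1,2-reduction only and spare the alkenes and the vinylstannane.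

**Step 5**
Reactants: 12 dimethyl squarate
Product: 15 3-methoxy-4-methylcyclobut-3-ene-1,2-dione, via lithium alkoxide 13 (not isolated), via trifluoroacetate 14 (not isolated)
Conditions: MeLi (1.05 equiv), THF, −78 °C; then (CF3CO)2O, −78 °C; H2O, → rt
Reagents that add atoms: methyllithium, [Li]C; water, O
Why: 1,2-Addition of MeLi to one vinylogous ester carbonyl, trifluoroacetylation, ionisation and hydrolytic loss of methanol (1,3-carbonyl transposition) is the standard route to 3-alkoxy-4-alkylcyclobutenediones.

**Step 6**
Reactants: 11 (4S)-7-methyl-3-methylidene-2-(trimethylstannyl)octa-1,6-dien-4-ol; 15 3-methoxy-4-methylcyclobut-3-ene-1,2-dione; 16 angelic anhydride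
Product: 20 (4S)-2-(1-hydroxy-2-methoxy-3-methyl-4-oxocyclobut-2-en-1-yl)-7-methyl-3-methylideneocta-1,6-dien-4-yl (2Z)-2-methylbut-2-enoate (both epimers at the ring carbinol carbon), via dilithio dianion 17 (not isolated), via dilithium dialkoxide 18 (not isolated), via lithium alkoxide ester 19 (not isolated)
Conditions: MeLi (2.05 equiv), THF, −78 → −40 °C; then 15 (1.0 equiv), −78 °C; then 16 (1.1 equiv), −78 → −40 °C; aq. NH4Cl
Reagents that add atoms: none
Why: Deprotonation and tin–lithium exchange give a chelated alkoxide–vinyllithium that should add to the more electrophilic ketone of 15 (the one flanked by C–OMe, not the vinylogous ester carbonyl), and the secondary lithium alkoxide of 18 should be acylated by the hindered anhydride in preference to the tertiary cyclobutenyl alkoxide, a low-temperature alkoxide acylation that is known to keep the (Z)-geometry; the new tertiary carbinol centre forms as both epimers, which does not matter.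

**Step 7**
Reactants: 20 (4S)-2-(1-hydroxy-2-methoxy-3-methyl-4-oxocyclobut-2-en-1-yl)-7-methyl-3-methylideneocta-1,6-dien-4-yl (2Z)-2-methylbut-2-enoate
Product: 24 (3S)-2-(5-methoxy-4-methyl-3,6-dioxocyclohexa-1,4-dien-1-yl)-6-methylhepta-1,5-dien-3-yl (2Z)-2-methylbut-2-enoate (target), via dienylketene 21 (not isolated), via cyclohexadienone 22 (not isolated), via hydroquinone 23 (not isolated)
Conditions: toluene (degassed, dilute), 110 °C; then Ag2O, MgSO4, rt
Reagents that add atoms: none
Why: Heating should open the cyclobutenone by conrotatory 4π electrocyclic cleavage of the bond between the carbonyl carbon and the carbinol carbon, the hydroxyl rotating outward and the dienyl group inward, to give (Z)-dienylketene 21. Disrotatory 6π electrocyclisation then joins the ketene carbon to the terminal CH2 of the directly attached vinyl unit, closing the six-membered carbocycle in an all-carbon 6π mode; enolisation of dienone 22 gives hydroquinone 23, which Ag2O dehydrogenates to the quinone. The closest known reaction type is the Moore rearrangement of 4-alkenyl-4-hydroxycyclobutenones to hydroquinones and quinones. No stereocentre is created: the tertiary carbinol carbon becomes a carbonyl carbon, so both epimers of 20 converge, and the (S)-carbinol and the (Z)-ester lie outside the reacting π system. The step needs torquoselectivity (secured by the donor hydroxyl on the ring-opening carbon), the placement of OMe next to the carbonyl that carries the side-chain carbon (fixed by the site of addition in step 6) and periselectivity (the second methylene group is cross-conjugated and cannot reach the ketene).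

**Compound list**

1 | 1,4-dichlorobut-2-yne | ClCC#CCCl | starting material
2 | (1-chlorobuta-2,3-dien-2-yl)trimethylstannane | C=C=C(CCl)[Sn](C)(C)C | intermediate (not isolated)
3 | 2,3-bis(trimethylstannyl)buta-1,3-diene | C=C([Sn](C)(C)C)C(=C)[Sn](C)(C)C | intermediate
4 | 4-methylpent-3-enoic acid | CC(C)=CCC(=O)O | starting material
5 | 1-(1H-imidazol-1-yl)-4-methylpent-3-en-1-one | CC(C)=CCC(=O)n1ccnc1 | intermediate (not isolated)
6 | N-methoxy-N,4-dimethylpent-3-enamide | CC(C)=CCC(=O)N(C)OC | intermediate
7 | [3-(trimethylstannyl)buta-1,3-dien-2-yl]lithium | [Li]C(=C)C(=C)[Sn](C)(C)C | intermediate (not isolated)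
8 | lithium 4-[methoxy(methyl)amino]-7-methyl-3-methylidene-2-(trimethylstannyl)octa-1,6-dien-4-olate | [Li]OC(CC=C(C)C)(N(C)OC)C(=C)C(=C)[Sn](C)(C)C | intermediate (not isolated)
9 | 7-methyl-3-methylidene-2-(trimethylstannyl)octa-1,6-dien-4-one | C=C([Sn](C)(C)C)C(=C)C(=O)CC=C(C)C | intermediate
10 | 2-{[(4S)-7-methyl-3-methylidene-2-(trimethylstannyl)octa-1,6-dien-4-yl]oxy}-1,3,2-benzodioxaborole | C=C([Sn](C)(C)C)C(=C)[C@H](CC=C(C)C)OB1Oc2ccccc2O1 | intermediate (not isolated)
11 | (4S)-7-methyl-3-methylidene-2-(trimethylstannyl)octa-1,6-dien-4-ol | C=C([Sn](C)(C)C)C(=C)[C@H](CC=C(C)C)O | intermediate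
12 | dimethyl squarate (3,4-dimethoxycyclobut-3-ene-1,2-dione) | COC1=C(OC)C(=O)C1=O | starting material
13 | lithium 2,3-dimethoxy-1-methyl-4-oxocyclobut-2-en-1-olate | [Li]OC1(C)C(OC)=C(OC)C1=O | intermediate (not isolated)
14 | 2,3-dimethoxy-1-methyl-4-oxocyclobut-2-en-1-yl trifluoroacetate | CC1(OC(=O)C(F)(F)F)C(OC)=C(OC)C1=O | intermediate (not isolated)
15 | 3-methoxy-4-methylcyclobut-3-ene-1,2-dione | CC1=C(OC)C(=O)C1=O | intermediate
16 | angelic anhydride, (2Z)-2-methylbut-2-enoic anhydride | C/C=C(/C)C(=O)OC(=O)/C(C)=C\C | starting material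
17 | lithium (4S)-2-lithio-7-methyl-3-methylideneocta-1,6-dien-4-olate | [Li]C(=C)C(=C)[C@H](CC=C(C)C)O[Li] | intermediate (not isolated)
18 | dilithium dialkoxide of (4S)-2-(1-hydroxy-2-methoxy-3-methyl-4-oxocyclobut-2-en-1-yl)-7-methyl-3-methylideneocta-1,6-dien-4-ol | [Li]OC1(C(=C)C(=C)[C@H](CC=C(C)C)O[Li])C(OC)=C(C)C1=O | intermediate (not isolated)
19 | lithium 2-methoxy-3-methyl-1-{(4S)-7-methyl-3-methylidene-4-[(2Z)-2-methylbut-2-enoyloxy]octa-1,6-dien-2-yl}-4-oxocyclobut-2-en-1-olate | [Li]OC1(C(=C)C(=C)[C@H](CC=C(C)C)OC(=O)/C(C)=C\C)C(OC)=C(C)C1=O | intermediate (not isolated)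
20 | (4S)-2-(1-hydroxy-2-methoxy-3-methyl-4-oxocyclobut-2-en-1-yl)-7-methyl-3-methylideneocta-1,6-dien-4-yl (2Z)-2-methylbut-2-enoate, both epimers at the ring carbinol carbon | OC1(C(=C)C(=C)[C@H](CC=C(C)C)OC(=O)/C(C)=C\C)C(OC)=C(C)C1=O | intermediate
21 | (4S)-2-[(1Z)-1-hydroxy-2-methoxy-3-methyl-4-oxobuta-1,3-dien-1-yl]-7-methyl-3-methylideneocta-1,6-dien-4-yl (2Z)-2-methylbut-2-enoate | O=C=C(C)/C(OC)=C(/O)C(=C)C(=C)[C@H](CC=C(C)C)OC(=O)/C(C)=C\C | intermediate (not isolated)
22 | (3S)-2-(2-hydroxy-3-methoxy-4-methyl-5-oxocyclohexa-1,3-dien-1-yl)-6-methylhepta-1,5-dien-3-yl (2Z)-2-methylbut-2-enoate | O=C1CC(C(=C)[C@H](CC=C(C)C)OC(=O)/C(C)=C\C)=C(O)C(OC)=C1C | intermediate (not isolated)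
23 | (3S)-2-(2,5-dihydroxy-3-methoxy-4-methylphenyl)-6-methylhepta-1,5-dien-3-yl (2Z)-2-methylbut-2-enoate | Cc1c(O)cc(C(=C)[C@H](CC=C(C)C)OC(=O)/C(C)=C\C)c(O)c1OC | intermediate (not isolated)
24 | (3S)-2-(5-methoxy-4-methyl-3,6-dioxocyclohexa-1,4-dien-1-yl)-6-methylhepta-1,5-dien-3-yl (2Z)-2-methylbut-2-enoate | C=C(C1=CC(=O)C(C)=C(OC)C1=O)[C@H](CC=C(C)C)OC(=O)/C(C)=C\C | target

**Step count**

Total steps: 7. Longest linear sequence: 5 (steps 1, 3, 4, 6, 7; steps 2 and 5 are side branches).

**Steps most likely to fail**

Step 6. The two alkoxides of 18 may be acylated without discrimination, the free secondary alkoxide may attack the vinylogous ester carbon of the four-membered ring with loss of methoxide, or the tin–lithium exchange may stall next to the alkoxide. The fallback sets out from 11 and returns at 24. Silylation of 11 (TBSCl, imidazole, DMF) gives the silyl ether F1. Tin–lithium exchange (MeLi, THF, −78 °C) and addition to 15 should give the cyclobutenone F2. Thermolysis in toluene at 110 °C followed by Ag2O should give the quinone silyl ether F3. HF·pyridine (THF, 0 °C) should free the quinone alcohol F4. F4 is then esterified with the mixed anhydride made from angelic acid and 2,4,6-trichlorobenzoyl chloride (Et3N, toluene, 80 °C, no 4-(dimethylamino)pyridine) to give 24.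

Step 3. Proton transfer from the doubly activated CH2 of amide 6 to the basic vinyllithium may compete with addition, the amine released on quench may add to the enone, and the 2-acyldiene may dimerise by a [4+2] reaction before it is reduced. The fallback sets out from 7 (made from 3 as in step 3) and from 4, and returns at 9. Transmetalation of 7 with ZnCl2 (THF, −78 → 0 °C) gives the dienylzinc chloride F5. Acid 4 with oxalyl chloride (cat. DMF, CH2Cl2) gives 4-methylpent-3-enoyl chloride F6. Negishi acylation of F5 with F6 (Pd(PPh3)4, zerovalent palladium, THF, 0 °C) should give 9 with a non-basic nucleophile and without a free amine; 9 is again reduced at once.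

Step 4. The catalyst may not discriminate well enough between the dienyl and the CH2-prenyl group (poor facial selectivity), or conjugate reduction may compete. The fallback sets out from 9 and returns at 11. Luche reduction (NaBH4, CeCl3·7H2O, MeOH, −78 °C) gives the racemic alcohol F7. Sharpless kinetic resolution (Ti(OiPr)4, D-(−)-diisopropyl tartrate, t-BuOOH, 4 Å molecular sieves, CH2Cl2, −20 °C) should epoxidise the (4R)-enantiomer to the epoxy alcohol F8 and leave the (4S)-alcohol, which is 11.

**Further compounds**

F1 | step 6 | tert-butyldimethyl{[(4S)-7-methyl-3-methylidene-2-(trimethylstannyl)octa-1,6-dien-4-yl]oxy}silane | C=C([Sn](C)(C)C)C(=C)[C@H](CC=C(C)C)O[Si](C)(C)C(C)(C)C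
F2 | step 6 | 4-{(4S)-4-[(tert-butyldimethylsilyl)oxy]-7-methyl-3-methylideneocta-1,6-dien-2-yl}-4-hydroxy-3-methoxy-2-methylcyclobut-2-en-1-one | OC1(C(=C)C(=C)[C@H](CC=C(C)C)O[Si](C)(C)C(C)(C)C)C(OC)=C(C)C1=O
F3 | step 6 | 2-{(3S)-3-[(tert-butyldimethylsilyl)oxy]-6-methylhepta-1,5-dien-2-yl}-6-methoxy-5-methylcyclohexa-2,5-diene-1,4-dione | C=C(C1=CC(=O)C(C)=C(OC)C1=O)[C@H](CC=C(C)C)O[Si](C)(C)C(C)(C)C
F4 | step 6 | 2-[(3S)-3-hydroxy-6-methylhepta-1,5-dien-2-yl]-6-methoxy-5-methylcyclohexa-2,5-diene-1,4-dione | C=C(C1=CC(=O)C(C)=C(OC)C1=O)[C@H](CC=C(C)C)O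
F5 | step 3 | chloro[3-(trimethylstannyl)buta-1,3-dien-2-yl]zinc | Cl[Zn]C(=C)C(=C)[Sn](C)(C)C
F6 | step 3 | 4-methylpent-3-enoyl chloride | CC(C)=CCC(Cl)=O
F7 | step 4 | rac-7-methyl-3-methylidene-2-(trimethylstannyl)octa-1,6-dien-4-ol | C=C([Sn](C)(C)C)C(=C)C(CC=C(C)C)O
F8 | step 4 | (1R)-4-methyl-1-{(2S)-2-[1-(trimethylstannyl)ethenyl]oxiran-2-yl}pent-3-en-1-ol | C=C([Sn](C)(C)C)[C@]1(CO1)[C@@H](CC=C(C)C)O
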